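## Retrosynthetic overview

1. Sarothralin ⇒ cut the aryl C3–CH2 bond: an oxidative C(sp3)–H/C(sp2)–H coupling (the new step) joins the C‑methyl triketone norflavesone to 2,4‑dihydroxy‑6‑prenyloxybenzophenone; the bridging CH2 is norflavesone's ring methyl.
2. Norflavesone ⇒ dearomative C‑trimethylation of phlorisobutyrophenone ⇒ Friedel–Crafts acylation of phloroglucinol with isobutyryl chloride.
3. Prenyloxybenzophenone ⇒ ortho‑O‑prenylation of 2,4,6‑trihydroxybenzophenone with the para OH masked as a TIPS ether ⇒ Friedel–Crafts benzoylation of phloroglucinol.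
4. Ring order: no ring is built. Both carbocycles come from phloroglucinol; the filicinic ring is made by dearomatisation first (step 2), the aryl ring is elaborated next (steps 3–6), and the two are joined last (step 7).

Assumption: the target SMILES has no stereocentre and no stereogenic double bond, so the compound is achiral and no enantio‑ or diastereocontrol is needed; it is made as the enol tautomer drawn.

## Route

Step 1
Reactants: 1 phloroglucinol; 2 isobutyryl chloride
Product: 3 2,4,6‑trihydroxyisobutyrophenone (phlorisobutyrophenone)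
Conditions: AlCl3 (3.5 equiv), PhNO2/CH2Cl2, 0 → 50 °C; then ice/1 M HCl
Reagents that add atoms: none
Why: Friedel–Crafts C‑acylation of the strongly activated triol stops after one acyl group because the chelated aryl ketone deactivates the ring; no stereocentre is formed.

Step 2
Reactants: 3 2,4,6‑trihydroxyisobutyrophenone
Product: 4 norflavesone (3,5‑dihydroxy‑4,6,6‑trimethyl‑2‑(2‑methylpropanoyl)cyclohexa‑2,4‑dien‑1‑one)
Conditions: NaOMe (3.0 equiv), MeI (3.0 equiv), MeOH, 0 °C → rt
Reagents that add atoms: iodomethane, CI
Why: Base‑mediated dearomative C‑methylation (enolate SN2 alkylation) occurs at the two soft ring carbons, and any order of three methylations converges on the same 4,6,6‑trimethyl triketone, whose C6 carries two identical methyls and is not a stereocentre.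

Step 3
Reactants: 1 phloroglucinol; 5 benzoyl chloride
Product: 6 2,4,6‑trihydroxybenzophenone
Conditions: AlCl3 (3.5 equiv), PhNO2, rt → 60 °C; then ice/1 M HCl
Reagents that add atoms: none
Why: Friedel–Crafts benzoylation of phloroglucinol, mono‑selective for the same reason as step 1 (any O‑benzoate formed undergoes Fries rearrangement under the conditions).

Step 4
Reactants: 6 2,4,6‑trihydroxybenzophenone
Product: 7 2,6‑dihydroxy‑4‑(triisopropylsilyloxy)benzophenone
Conditions: TIPSCl (1.05 equiv), imidazole (2.2 equiv), DMF, 0 °C
Reagents that add atoms: triisopropylsilyl chloride (TIPSCl), CC(C)[Si](Cl)(C(C)C)C(C)C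
Why: Site‑selective O‑silylation, because the para 4‑OH is the only hydroxyl not hydrogen‑bonded to the ketone and is the most acidic and least hindered, so the bulky silyl chloride takes it alone.

Step 5
Reactants: 7 2,6‑dihydroxy‑4‑(triisopropylsilyloxy)benzophenone; 8 prenyl bromide
Product: 9 2‑hydroxy‑6‑(3‑methylbut‑2‑enyloxy)‑4‑(triisopropylsilyloxy)benzophenone
Conditions: K2CO3 (1.2 equiv), prenyl bromide (1.1 equiv), acetone, rt
Reagents that add atoms: none
Why: Williamson ether synthesis (SN2) on one of the two equivalent ortho hydroxyls; after the first alkylation the remaining OH is strongly chelated to the carbonyl and poorly nucleophilic, which stops the reaction at the mono‑ether while the para oxygen is blocked by TIPS.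

Step 6
Reactants: 9 2‑hydroxy‑6‑(3‑methylbut‑2‑enyloxy)‑4‑(triisopropylsilyloxy)benzophenone
Product: 10 2,4‑dihydroxy‑6‑(3‑methylbut‑2‑enyloxy)benzophenone
Conditions: TBAF (1.1 equiv), AcOH (1.1 equiv), THF, 0 °C
Reagents that add atoms: none
Why: Fluoride‑induced desilylation driven by the Si–F bond, buffered with acetic acid so that the acid‑ and heat‑sensitive aryl prenyl ether is untouched.

Step 7
Reactants: 4 norflavesone; 10 2,4‑dihydroxy‑6‑(3‑methylbut‑2‑enyloxy)benzophenone
Product: 12 sarothralin, via filicinic methide 11 (not isolated)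
Conditions: Ag2O (1.1 equiv), TEMPO (20 mol %), 10 (1.5 equiv), THF, 0 °C → rt, dark, 4 added over 2 h; then 1 M HCl wash
Reagents that add atoms: none
Why: Proposed new method: an oxidative cross‑dehydrogenative C(sp3)–H/C(sp2)–H coupling (dehydrogenative Michael/Friedel–Crafts alkylation) in which Ag2O, with catalytic TEMPO as hydrogen‑atom shuttle (TEMPO‑H is re‑oxidised by Ag2O), removes the enol O–H hydrogen of 4 and then a C‑methyl hydrogen of the resulting captodative radical to give the 6‑methylidene trione 11, a vinylogous ortho‑quinone methide, which is captured in conjugate fashion by the most nucleophilic carbon of 10 (C3, flanked by the two free hydroxyls and less hindered than C5 next to the prenyl ether) and then tautomerises back to the arene to give 12; selectivity is expected because the triketone enol is easier to dehydrogenate than the benzoyl‑deactivated, hydrogen‑bonded phenol, because C‑addition of a phloroglucinol carbon to the unsubstituted methide should outrun hetero‑Diels–Alder capture by the unactivated prenyl alkene, and because neither partner can form a methylene‑bridged homodimer (4 has no free ring C–H and 10 carries no C1 unit); the closest known reaction types are the Ag2O/TEMPO dehydrogenation of C‑methyl acylfilicinic acids to such methides with hetero‑Diels–Alder trapping by alkenes, and the Michael addition of acylphloroglucinols to pre‑formed alkylidene triketones or Mannich‑base‑derived methides, whereas carbon capture by a free phenol under the oxidative conditions to forge a methylene bridge has, to my knowledge, not been shown.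

## Compound list

1 | phloroglucinol (benzene‑1,3,5‑triol) | Oc1cc(O)cc(O)c1 | starting material
2 | isobutyryl chloride (2‑methylpropanoyl chloride) | CC(C)C(Cl)=O | starting material
3 | 2,4,6‑trihydroxyisobutyrophenone (phlorisobutyrophenone) | CC(C)C(=O)c1c(O)cc(O)cc1O | intermediate
4 | norflavesone (3,5‑dihydroxy‑4,6,6‑trimethyl‑2‑(2‑methylpropanoyl)cyclohexa‑2,4‑dien‑1‑one) | CC1=C(O)C(C)(C)C(=O)C(C(=O)C(C)C)=C1O | intermediate
5 | benzoyl chloride | O=C(Cl)c1ccccc1 | starting material
6 | 2,4,6‑trihydroxybenzophenone | O=C(c1ccccc1)c1c(O)cc(O)cc1O | intermediate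
7 | 2,6‑dihydroxy‑4‑(triisopropylsilyloxy)benzophenone | CC(C)[Si](Oc1cc(O)c(C(=O)c2ccccc2)c(O)c1)(C(C)C)C(C)C | intermediate
8 | prenyl bromide (1‑bromo‑3‑methylbut‑2‑ene) | CC(C)=CCBr | starting material
9 | 2‑hydroxy‑6‑(3‑methylbut‑2‑enyloxy)‑4‑(triisopropylsilyloxy)benzophenone | CC(C)=CCOc1cc(O[Si](C(C)C)(C(C)C)C(C)C)cc(O)c1C(=O)c1ccccc1 | intermediate
10 | 2,4‑dihydroxy‑6‑(3‑methylbut‑2‑enyloxy)benzophenone | CC(C)=CCOc1cc(O)cc(O)c1C(=O)c1ccccc1 | intermediate
11 | filicinic methide (5‑hydroxy‑2,2‑dimethyl‑6‑methylidene‑4‑(2‑methylpropanoyl)cyclohex‑4‑ene‑1,3‑dione) | C=C1C(=O)C(C)(C)C(=O)C(C(=O)C(C)C)=C1O | intermediate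
12 | sarothralin ([2,4‑dihydroxy‑3‑{[2,6‑dihydroxy‑3,3‑dimethyl‑5‑(2‑methylpropanoyl)‑4‑oxocyclohexa‑1,5‑dien‑1‑yl]methyl}‑6‑(3‑methylbut‑2‑enyloxy)phenyl](phenyl)methanone) | CC(C)=CCOc1cc(O)c(CC2=C(O)C(C)(C)C(=O)C(C(=O)C(C)C)=C2O)c(O)c1C(=O)c1ccccc1 | target

## Summary and risks

Total step count: 7.
Longest linear sequence: 5 steps (steps 3–7, from 1 to 12); the other branch is 3 steps (steps 1, 2, 7).

Three steps most likely to fail:

**Step 7 (the proposed new coupling).** The risks are over‑oxidation of 12 (it contains the same enol motif as 4), oxidation of phenol 10, capture of 11 by the prenyl alkene, and attack at C5 instead of C3. The fallback uses known chemistry, sets out from 3 and comes back to the route at 12. Compound 3 is C‑methylated only twice (MeI 2.1 equiv, NaOMe, MeOH, 0 °C → rt) to isobutyrylfilicinic acid F1. F1 is aminomethylated at its free ring carbon with Eschenmoser's salt (CH2Cl2, rt; Mannich reaction) to the Mannich base 4‑[(dimethylamino)methyl]‑3,5‑dihydroxy‑6,6‑dimethyl‑2‑(2‑methylpropanoyl)cyclohexa‑2,4‑dien‑1‑one F2. Heating F2 with 10 (1.2 equiv, dioxane, 70 °C, nitrogen purge) expels dimethylamine, releases methide 11 without any oxidant, and lets it add to C3 of 10 to give 12.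

**Step 5 (mono‑O‑prenylation ortho to the ketone).** The risks are C‑prenylation of the electron‑rich ring, bis‑alkylation, and loss or migration of the silyl group under carbonate. The fallback sets out from 7 and comes back at 9. The phenoxide SN2 reaction is replaced by a Mitsunobu redox condensation of 7 with 3‑methylbut‑2‑en‑1‑ol (PPh3, DIAD, THF, 0 °C → rt). This activates the alcohol instead of deprotonating the phenol, so the medium stays neutral, O‑alkylation is exclusive and the silyl ether is not exposed to base. It makes no new compound (F0).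

**Step 2 (threefold dearomative methylation).** The risk is a statistical mixture of di‑, tri‑ and tetramethyl products plus O‑methyl ethers. The fallback sets out from 2 and comes back at 4. Isobutyryl chloride 2 acylates purchased 2‑methylphloroglucinol F3 in place of 1 (AlCl3, PhNO2/CH2Cl2, 0 → 50 °C) to give 2,4,6‑trihydroxy‑3‑methylisobutyrophenone F4, in which the future bridging methyl is already in place. F4 then needs only two further C‑methylations (MeI 2.0 equiv, NaOMe, MeOH), both of which lead to 4 whichever ring carbon reacts first.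

## Further compounds

F1 | step 7 | isobutyrylfilicinic acid (3,5‑dihydroxy‑6,6‑dimethyl‑2‑(2‑methylpropanoyl)cyclohexa‑2,4‑dien‑1‑one) | CC(C)C(=O)C1=C(O)C=C(O)C(C)(C)C1=O
F2 | step 7 | 4‑[(dimethylamino)methyl]‑3,5‑dihydroxy‑6,6‑dimethyl‑2‑(2‑methylpropanoyl)cyclohexa‑2,4‑dien‑1‑one (Mannich base) | CN(C)CC1=C(O)C(C)(C)C(=O)C(C(=O)C(C)C)=C1O
F0 | step 5 | none | none
F3 | step 2 | 2‑methylphloroglucinol (2,4,6‑trihydroxytoluene; bought, not made) | Cc1c(O)cc(O)cc1O
F4 | step 2 | 2,4,6‑trihydroxy‑3‑methylisobutyrophenone | CC(C)C(=O)c1c(O)cc(O)c(C)c1O
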